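## Retrosynthetic overview

1. The target is ring A (methyl orsellinate unit)–CH2–ring B (hydroxyquinol unit)–O–ring C (haematommate unit). No ring is built: all three benzene rings are bought, ring B is joined to ring C first (ether), and ring A is added last (methylene bridge).
2. Bold last step: instead of pairing a protected benzyl halide with a protected orsellinate, acidic methanol strips three MOM groups, the benzylic alcohol of ring B collapses to an ortho-quinone methide, and unprotected methyl orsellinate captures it at C-3.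
3. Diaryl ether: no copper (Ullmann) coupling; SNAr of a ring B phenoxide on a ring C aryl fluoride flanked by CHO and CO2Me.
4. Ring B phenol: the formyl carbon of orcylaldehyde is excised (Dakin/Baeyer–Villiger) to unmask the ether oxygen, and the bridging carbon is placed between the two OMOM groups by directed metalation.
5. Ring C fluoride: ArBr → ArOH → ArOMOM, then magnesiation between F and OMOM and formylation.

Assumption: the target has no stereocentre and no stable atropisomer (it is achiral), so no stereocontrol is needed; compounds 1, 7 and 14 are taken as catalogue chemicals.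

## Route

Step 1
Reactants: 1 2,4-dihydroxy-6-methylbenzaldehyde (orcylaldehyde)
Product: 2 2,4-bis(methoxymethoxy)-6-methylbenzaldehyde
Conditions: NaH (2.5 equiv), MOMCl (2.5 equiv), DMF, 0 °C to rt
Reagents that add atoms: chloromethyl methyl ether (MOMCl), COCCl
Why: Williamson-type O-alkylation (MOM protection) of both sodium phenoxides, the hydrogen-bonded 2-OH included once NaH has deprotonated it; no stereocentre is involved.

Step 2
Reactants: 2 2,4-bis(methoxymethoxy)-6-methylbenzaldehyde
Product: 4 2,4-bis(methoxymethoxy)-6-methylphenol, via aryl formate 3 (not isolated)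
Conditions: mCPBA (1.3 equiv), CH2Cl2, 0 °C to rt; aq. NaHCO3 wash; then K2CO3 (0.2 equiv), MeOH, rt
Reagents that add atoms: 3-chloroperoxybenzoic acid (mCPBA), OOC(=O)c1cccc(Cl)c1
Why: Baeyer–Villiger (Dakin-type) oxidation in which the electron-rich 2,4-dialkoxy-6-methylphenyl group migrates in preference to hydride, so the formyl carbon leaves as formate and its methanolysis unmasks the one phenol oxygen that becomes the ether bridge while the two native oxygens stay masked.

Step 3
Reactants: 4 2,4-bis(methoxymethoxy)-6-methylphenol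
Product: 6 3-(hydroxymethyl)-2,4-bis(methoxymethoxy)-6-methylphenol, via dilithio species 5 (not isolated)
Conditions: n-BuLi (2.4 equiv), TMEDA, THF, 0 °C to rt; then (CH2O)n, −78 °C to rt; H2O
Reagents that add atoms: formaldehyde (from paraformaldehyde), C=O
Why: Directed ortho-metalation: after O-lithiation, the second equivalent of n-BuLi removes the only ring proton flanked by two chelating OMOM groups (meta to the phenoxide, so little deactivated), and the aryllithium adds to formaldehyde to place the benzylic alcohol exactly between the two masked phenols.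

Step 4
Reactants: 7 methyl 4-bromo-2-fluoro-6-methylbenzoate
Product: 9 methyl 2-fluoro-4-hydroxy-6-methylbenzoate, via pinacol boronate 8 (not isolated)
Conditions: B2pin2, Pd(dppf)Cl2 (3 mol %), KOAc, 1,4-dioxane, 90 °C; then KHSO5 (as the triple salt 2KHSO5·KHSO4·K2SO4), acetone/H2O, rt
Reagents that add atoms: bis(pinacolato)diboron, CC1(C)OB(OC1(C)C)B1OC(C)(C)C(C)(C)O1 (boron of 8 only); potassium peroxymonosulfate, [K+].[O-]S(=O)(=O)OO (the phenol oxygen)
Why: Miyaura borylation of the unhindered aryl bromide (oxidative addition to zerovalent palladium, acetate-assisted transmetalation) followed by ipso-oxidation of the C–B bond (1,2-aryl shift from boron to oxygen) gives the phenol without touching the hindered ester or the aryl fluoride.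

Step 5
Reactants: 9 methyl 2-fluoro-4-hydroxy-6-methylbenzoate
Product: 10 methyl 2-fluoro-4-(methoxymethoxy)-6-methylbenzoate
Conditions: NaH (1.2 equiv), MOMCl (1.2 equiv), DMF, 0 °C
Reagents that add atoms: chloromethyl methyl ether (MOMCl), COCCl
Why: Williamson-type MOM protection of the acidic para-ester phenol, which also installs the chelating directing group needed for step 6.

Step 6
Reactants: 10 methyl 2-fluoro-4-(methoxymethoxy)-6-methylbenzoate
Product: 12 methyl 2-fluoro-3-formyl-4-(methoxymethoxy)-6-methylbenzoate, via arylmagnesium chloride 11 (not isolated)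
Conditions: TMPMgCl·LiCl (1.3 equiv), THF, −20 to 0 °C; then DMF, −20 °C to rt; aq. NH4Cl
Reagents that add atoms: N,N-dimethylformamide (DMF), CN(C)C=O
Why: Directed magnesiation with the ester-tolerant amide base TMPMgCl·LiCl removes the ring proton lying between fluorine (inductive acidification) and OMOM (chelation), and the arylmagnesium, kept cold to avoid aryne formation, is formylated by DMF (Bouveault-type formylation).

Step 7
Reactants: 6 3-(hydroxymethyl)-2,4-bis(methoxymethoxy)-6-methylphenol; 12 methyl 2-fluoro-3-formyl-4-(methoxymethoxy)-6-methylbenzoate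
Product: 13 methyl 3-formyl-2-[3-(hydroxymethyl)-2,4-bis(methoxymethoxy)-6-methylphenoxy]-4-(methoxymethoxy)-6-methylbenzoate
Conditions: Cs2CO3 (1.5 equiv), DMF, 50 °C, argon
Reagents that add atoms: none
Why: Nucleophilic aromatic substitution (addition–elimination): the fluoride is flanked by an ortho-formyl and an ortho-ester group that both stabilise the Meisenheimer adduct, and under carbonate only the phenol of 6 (not its benzylic alcohol) is deprotonated, so the tetra-ortho-substituted diaryl ether forms without copper.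

Step 8
Reactants: 13 methyl 3-formyl-2-[3-(hydroxymethyl)-2,4-bis(methoxymethoxy)-6-methylphenoxy]-4-(methoxymethoxy)-6-methylbenzoate; 14 methyl 2,4-dihydroxy-6-methylbenzoate (methyl orsellinate, 5 equiv, excess recovered)
Product: 17 praesorether F, via triol benzylic alcohol 15 (not isolated), via ortho-quinone methide 16 (not isolated)
Conditions: HCl (1.25 M in MeOH), 45 °C; aq. work-up
Reagents that add atoms: none
Why: Acidic methanol removes the three MOM groups as dimethoxymethane, the 2,6-dihydroxybenzylic alcohol loses water to an ortho-quinone methide, and methyl orsellinate traps it by Friedel–Crafts-type conjugate addition at C-3 (between its two hydroxyls, the site that also takes formylation to haematommates), rearomatising ring B, while methanol as solvent keeps ring C as the open methyl ester; no stereocentre is created.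

## Compound list

1 | 2,4-dihydroxy-6-methylbenzaldehyde (orcylaldehyde) | Cc1cc(O)cc(O)c1C=O | starting material
2 | 2,4-bis(methoxymethoxy)-6-methylbenzaldehyde | Cc1cc(OCOC)cc(OCOC)c1C=O | intermediate
3 | 2,4-bis(methoxymethoxy)-6-methylphenyl formate | Cc1cc(OCOC)cc(OCOC)c1OC=O | intermediate
4 | 2,4-bis(methoxymethoxy)-6-methylphenol | Cc1cc(OCOC)cc(OCOC)c1O | intermediate
5 | lithium 3-lithio-2,4-bis(methoxymethoxy)-6-methylphenoxide | Cc1cc(OCOC)c([Li])c(OCOC)c1O[Li] | intermediate
6 | 3-(hydroxymethyl)-2,4-bis(methoxymethoxy)-6-methylphenol | Cc1cc(OCOC)c(CO)c(OCOC)c1O | intermediate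
7 | methyl 4-bromo-2-fluoro-6-methylbenzoate | COC(=O)c1c(C)cc(Br)cc1F | starting material
8 | methyl 2-fluoro-6-methyl-4-(4,4,5,5-tetramethyl-1,3,2-dioxaborolan-2-yl)benzoate | COC(=O)c1c(C)cc(B2OC(C)(C)C(C)(C)O2)cc1F | intermediate
9 | methyl 2-fluoro-4-hydroxy-6-methylbenzoate | COC(=O)c1c(C)cc(O)cc1F | intermediate
10 | methyl 2-fluoro-4-(methoxymethoxy)-6-methylbenzoate | COC(=O)c1c(C)cc(OCOC)cc1F | intermediate
11 | chloro[2-fluoro-3-(methoxycarbonyl)-6-(methoxymethoxy)-4-methylphenyl]magnesium (LiCl complex) | COC(=O)c1c(C)cc(OCOC)c([Mg]Cl)c1F | intermediate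
12 | methyl 2-fluoro-3-formyl-4-(methoxymethoxy)-6-methylbenzoate | COC(=O)c1c(C)cc(OCOC)c(C=O)c1F | intermediate
13 | methyl 3-formyl-2-[3-(hydroxymethyl)-2,4-bis(methoxymethoxy)-6-methylphenoxy]-4-(methoxymethoxy)-6-methylbenzoate | COC(=O)c1c(C)cc(OCOC)c(C=O)c1Oc1c(C)cc(OCOC)c(CO)c1OCOC | intermediate
14 | methyl 2,4-dihydroxy-6-methylbenzoate (methyl orsellinate) | COC(=O)c1c(C)cc(O)cc1O | starting material
15 | methyl 2-[2,4-dihydroxy-3-(hydroxymethyl)-6-methylphenoxy]-3-formyl-4-hydroxy-6-methylbenzoate | COC(=O)c1c(C)cc(O)c(C=O)c1Oc1c(C)cc(O)c(CO)c1O | intermediate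
16 | methyl 3-formyl-4-hydroxy-2-[(2-hydroxy-6-methyl-3-methylidene-4-oxocyclohexa-1,5-dien-1-yl)oxy]-6-methylbenzoate | C=C1C(=O)C=C(C)C(Oc2c(C=O)c(O)cc(C)c2C(=O)OC)=C1O | intermediate
17 | praesorether F, methyl 2-[3-[[2,6-dihydroxy-3-(methoxycarbonyl)-4-methylphenyl]methyl]-2,4-dihydroxy-6-methylphenoxy]-3-formyl-4-hydroxy-6-methylbenzoate (achiral) | COC(=O)c1c(C)cc(O)c(Cc2c(O)cc(C)c(Oc3c(C=O)c(O)cc(C)c3C(=O)OC)c2O)c1O | target

## Step count and risk

Total step count: 8. Longest linear sequence: 5 steps (1 → 2 → 3 → 7 → 8, or 4 → 5 → 6 → 7 → 8).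

The three steps most likely to fail:

Step 8 (final cascade). The risks are attack of 14 at C-5 instead of C-3, self-alkylation of the electron-rich ring B, and acid-promoted condensation of the ring C aldehyde with phenols. The fallback sets out from 13 and 14 and comes back at 17; it replaces the innate-selectivity Friedel–Crafts step by a regiodefined cross-coupling. Compound 14 is protected (MOMCl, NaH) as methyl 2,4-bis(methoxymethoxy)-6-methylbenzoate F8. F8 is magnesiated between its two OMOM groups with TMPMgCl·LiCl to chloro[3-(methoxycarbonyl)-2,6-bis(methoxymethoxy)-4-methylphenyl]magnesium F9, and ZnCl2 converts this to chloro[3-(methoxycarbonyl)-2,6-bis(methoxymethoxy)-4-methylphenyl]zinc F10, which tolerates aldehydes. The benzylic alcohol of 13 is turned (MsCl, Et3N, LiCl) into methyl 2-[3-(chloromethyl)-2,4-bis(methoxymethoxy)-6-methylphenoxy]-3-formyl-4-(methoxymethoxy)-6-methylbenzoate F11. Negishi coupling of F10 with F11 (Pd(OAc)2, SPhos, THF) gives penta-MOM praesorether F F12, and HCl in MeOH unmasks it to 17.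

Step 3 (dianion metalation and formaldehyde trapping). The lithium phenoxide may slow the second deprotonation, and paraformaldehyde trapping of a dianion can be inefficient. The fallback sets out from 4 and comes back at 6; it avoids the dianion by masking the phenol. Compound 4 is silylated (TBSCl, imidazole, DMF) to tert-butyl[2,4-bis(methoxymethoxy)-6-methylphenoxy]dimethylsilane F1. F1 is lithiated as a neutral arene with one equivalent of n-BuLi/TMEDA to [3-[tert-butyl(dimethyl)silyl]oxy-2,6-bis(methoxymethoxy)-4-methylphenyl]lithium F2, and paraformaldehyde gives [3-[tert-butyl(dimethyl)silyl]oxy-2,6-bis(methoxymethoxy)-4-methylphenyl]methanol F3. TBAF in THF removes the silyl group to give 6.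

Step 6 (magnesiation next to an ester). The base may be too weak for the F/OMOM-flanked proton, or may touch the ester or the ortho-methyl group. The fallback sets out from 7 and comes back at 12; it moves the metalation to the bromide stage, where the proton between F and Br is more acidic, and introduces oxygen afterwards. Compound 7 is magnesiated with TMPMgCl·LiCl at −20 °C to chloro[6-bromo-2-fluoro-3-(methoxycarbonyl)-4-methylphenyl]magnesium F4, and DMF gives methyl 4-bromo-2-fluoro-3-formyl-6-methylbenzoate F5. Miyaura borylation (B2pin2, Pd(dppf)Cl2, KOAc) gives methyl 2-fluoro-3-formyl-6-methyl-4-(4,4,5,5-tetramethyl-1,3,2-dioxaborolan-2-yl)benzoate F6. Trimethylamine N-oxide, which spares the aldehyde, oxidises F6 to methyl 2-fluoro-3-formyl-4-hydroxy-6-methylbenzoate F7, and MOMCl with i-Pr2NEt gives 12.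

## Further compounds

F1 | step 3 | tert-butyl[2,4-bis(methoxymethoxy)-6-methylphenoxy]dimethylsilane | Cc1cc(OCOC)cc(OCOC)c1O[Si](C)(C)C(C)(C)C
F2 | step 3 | [3-[tert-butyl(dimethyl)silyl]oxy-2,6-bis(methoxymethoxy)-4-methylphenyl]lithium | Cc1cc(OCOC)c([Li])c(OCOC)c1O[Si](C)(C)C(C)(C)C
F3 | step 3 | [3-[tert-butyl(dimethyl)silyl]oxy-2,6-bis(methoxymethoxy)-4-methylphenyl]methanol | Cc1cc(OCOC)c(CO)c(OCOC)c1O[Si](C)(C)C(C)(C)C
F4 | step 6 | chloro[6-bromo-2-fluoro-3-(methoxycarbonyl)-4-methylphenyl]magnesium | COC(=O)c1c(C)cc(Br)c([Mg]Cl)c1F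
F5 | step 6 | methyl 4-bromo-2-fluoro-3-formyl-6-methylbenzoate | COC(=O)c1c(C)cc(Br)c(C=O)c1F
F6 | step 6 | methyl 2-fluoro-3-formyl-6-methyl-4-(4,4,5,5-tetramethyl-1,3,2-dioxaborolan-2-yl)benzoate | COC(=O)c1c(C)cc(B2OC(C)(C)C(C)(C)O2)c(C=O)c1F
F7 | step 6 | methyl 2-fluoro-3-formyl-4-hydroxy-6-methylbenzoate | COC(=O)c1c(C)cc(O)c(C=O)c1F
F8 | step 8 | methyl 2,4-bis(methoxymethoxy)-6-methylbenzoate | COC(=O)c1c(C)cc(OCOC)cc1OCOC
F9 | step 8 | chloro[3-(methoxycarbonyl)-2,6-bis(methoxymethoxy)-4-methylphenyl]magnesium | COC(=O)c1c(C)cc(OCOC)c([Mg]Cl)c1OCOC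
F10 | step 8 | chloro[3-(methoxycarbonyl)-2,6-bis(methoxymethoxy)-4-methylphenyl]zinc | COC(=O)c1c(C)cc(OCOC)c([Zn]Cl)c1OCOC
F11 | step 8 | methyl 2-[3-(chloromethyl)-2,4-bis(methoxymethoxy)-6-methylphenoxy]-3-formyl-4-(methoxymethoxy)-6-methylbenzoate | COC(=O)c1c(C)cc(OCOC)c(C=O)c1Oc1c(C)cc(OCOC)c(CCl)c1OCOC
F12 | step 8 | methyl 3-formyl-2-[3-[[3-(methoxycarbonyl)-2,6-bis(methoxymethoxy)-4-methylphenyl]methyl]-2,4-bis(methoxymethoxy)-6-methylphenoxy]-4-(methoxymethoxy)-6-methylbenzoate (penta-MOM praesorether F) | COC(=O)c1c(C)cc(OCOC)c(Cc2c(OCOC)cc(C)c(Oc3c(C=O)c(OCOC)cc(C)c3C(=O)OC)c2OCOC)c1OCOC
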